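**Plan**
- Retrosynthesis: four benzyl ethers and one silyl ether are removed. The chromone ring is cut at its O–C2 and C2–C3 bonds, back to a C4 aldehyde of the dihydrobenzofuran and a protected phloroacetophenone. The formyl carbon is cut from C4 (leaving a chloride), the dihydrofuran at O1–C7a, and the open chain at the future C2–C3 bond (aldol).
- Forward: 2-bromo-3-hydroxybenzaldehyde is turned into an arylacetyl imide and joined to O-benzylvanillin by an Evans syn-aldol. Reduction and silylation follow, then the dihydrofuran ring (first ring) is closed by O1–C7a coupling. C4–Cl is converted to vinyl and then CHO, the chalcone is made, the pyranone ring (second ring) is closed, C3 of the chromone is hydroxylated, and the product is deprotected.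
- Enabling feature: O1 is an aryl ether oxygen that links the stereogenic benzylic C2 to arene carbon C7a, which lies between oxygenated C7 and C3a. C2 and C3 can therefore be fixed in an acyclic syn-1,3-diol monoether and the five-membered ring closed at the aryl–oxygen bond without touching them. Bromine marks C7a, and the less reactive chlorine holds C4 for the flavonol.
- Stereochemistry: both centres come from the one aldol controlled by (R)-4-benzyl-2-oxazolidinone ((2R,3R) adduct, then (1R,2S) diol, then (2R,3S) trans ring). No later step makes or breaks a bond at either centre.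

Key step: step 9

Remark: the locants O1, C2, C3, C3a, C4–C7 and C7a refer to the 2,3-dihydrobenzofuran core. Enol ether 4 is expected as an E/Z mixture and epoxide 23 as a mixture at the oxirane carbons; neither matters, because both elements disappear in the step that follows.

Step 1
Reactants: 1 2-bromo-3-hydroxybenzaldehyde
Product: 2 2-bromo-6-chloro-3-hydroxybenzaldehyde
Conditions: SO2Cl2 (1.05 equiv), CH2Cl2/Et2O, 0 °C → rt
Reagents that add atoms: sulfuryl chloride, O=S(=O)(Cl)Cl
Why: Electrophilic aromatic chlorination of a phenol, in which the hydroxyl group directs to its free para position C6 (C2 is blocked by bromine and the other ortho position, C4, is expected to be the least reactive site of a 3-hydroxybenzaldehyde toward halogenation), should give the 2,6-dihalo pattern and leave the aldehyde alone.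

Step 2
Reactants: 2 2-bromo-6-chloro-3-hydroxybenzaldehyde
Product: 3 3-(benzyloxy)-2-bromo-6-chlorobenzaldehyde
Conditions: BnBr, K2CO3, DMF, rt
Reagents that add atoms: benzyl bromide, BrCc1ccccc1
Why: Williamson ether synthesis on the acidic phenol should proceed cleanly with carbonate, which does not affect the non-enolisable aldehyde.

Step 3
Reactants: 3 3-(benzyloxy)-2-bromo-6-chlorobenzaldehyde
Product: 4 1-(benzyloxy)-2-bromo-4-chloro-3-(2-methoxyethenyl)benzene (E/Z mixture)
Conditions: Ph3P(CH2OMe)Cl, KOtBu, THF, 0 °C → rt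
Reagents that add atoms: (methoxymethyl)triphenylphosphonium chloride, [Cl-].COC[P+](c1ccccc1)(c1ccccc1)c1ccccc1
Why: Wittig olefination with the non-stabilised methoxymethylene ylide tolerates the two ortho halogens and should convert the aldehyde into the homologous enol ether, whose double-bond geometry is irrelevant because it is hydrolysed next.

Step 4
Reactants: 4 1-(benzyloxy)-2-bromo-4-chloro-3-(2-methoxyethenyl)benzene
Product: 6 2-[3-(benzyloxy)-2-bromo-6-chlorophenyl]acetic acid, via arylacetaldehyde 5 (not isolated)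
Conditions: 2 M HCl, THF, 50 °C; then NaClO2, NaH2PO4, 2-methyl-2-butene, t-BuOH/H2O, rt
Reagents that add atoms: water, O; sodium chlorite, [Na+].[O-]Cl=O
Why: Acid-catalysed enol ether hydrolysis should unmask the arylacetaldehyde, which Pinnick oxidation (chlorous acid, with 2-methyl-2-butene as hypochlorite scavenger) converts into the acid without touching the benzyl ether or the aryl halides.

Step 5
Reactants: 6 2-[3-(benzyloxy)-2-bromo-6-chlorophenyl]acetic acid; 7 (R)-4-benzyl-2-oxazolidinone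
Product: 9 (R)-4-benzyl-3-{2-[3-(benzyloxy)-2-bromo-6-chlorophenyl]acetyl}oxazolidin-2-one, via mixed pivalic anhydride 8 (not isolated)
Conditions: PivCl, Et3N, THF, −20 °C; then LiCl, 7, −20 °C → rt
Reagents that add atoms: none
Why: N-Acylation of the oxazolidinone through the mixed pivalic anhydride, with LiCl/Et3N supplying the lithium-bound carbamate nucleophile under conditions too mild to turn the arylacetyl unit into a ketene, should occur at the less hindered arylacetyl carbonyl of 8.

Step 6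
Reactants: 9 (R)-4-benzyl-3-{2-[3-(benzyloxy)-2-bromo-6-chlorophenyl]acetyl}oxazolidin-2-one; 10 4-(benzyloxy)-3-methoxybenzaldehyde
Product: 13 (R)-4-benzyl-3-[(2R,3R)-3-[4-(benzyloxy)-3-methoxyphenyl]-2-[3-(benzyloxy)-2-bromo-6-chlorophenyl]-3-hydroxypropanoyl]oxazolidin-2-one, via dibutylboron Z-enolate 11 (not isolated), via dibutylboron aldolate 12 (not isolated)
Conditions: Bu2BOTf, iPr2NEt, CH2Cl2, 0 °C; then 10, −78 → 0 °C; then pH 7 buffer, MeOH, 30% H2O2, 0 °C
Reagents that add atoms: none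
Why: Evans syn-aldol, in which soft enolisation gives the Z boron enolate and the aldehyde adds through a closed chair transition state with the imide carbonyls opposed, on the enolate face away from the auxiliary benzyl group, so that the (R)-auxiliary sets both new centres as (2R,3R) with the α-aryl and β-hydroxyl groups syn.

Step 7
Reactants: 13 (R)-4-benzyl-3-[(2R,3R)-3-[4-(benzyloxy)-3-methoxyphenyl]-2-[3-(benzyloxy)-2-bromo-6-chlorophenyl]-3-hydroxypropanoyl]oxazolidin-2-one
Product: 14 (1R,2S)-1-[4-(benzyloxy)-3-methoxyphenyl]-2-[3-(benzyloxy)-2-bromo-6-chlorophenyl]propane-1,3-diol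
Conditions: LiBH4, H2O (1 equiv), Et2O/THF, 0 °C
Reagents that add atoms: none
Why: Reductive cleavage of the N-acyl oxazolidinone by borohydride at the more electrophilic exocyclic carbonyl should release the auxiliary and the primary alcohol without touching either stereocentre (the descriptor at the aryl-bearing carbon changes from R to S only through the change in CIP ranking).

Step 8
Reactants: 14 (1R,2S)-1-[4-(benzyloxy)-3-methoxyphenyl]-2-[3-(benzyloxy)-2-bromo-6-chlorophenyl]propane-1,3-diol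
Product: 15 (1R,2S)-1-[4-(benzyloxy)-3-methoxyphenyl]-2-[3-(benzyloxy)-2-bromo-6-chlorophenyl]-3-[(triisopropylsilyl)oxy]propan-1-ol
Conditions: TIPSCl, imidazole, DMF, 0 °C → rt
Reagents that add atoms: triisopropylsilyl chloride, CC(C)[Si](Cl)(C(C)C)C(C)C
Why: Silyl ether formation with the bulky chlorosilane is expected only at the unhindered primary hydroxyl, and the triisopropylsilyl group is chosen because it resists migration to a neighbouring alkoxide and should withstand the later hydroxide, iodine/DMSO and dioxirane steps.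

Step 9
Reactants: 15 (1R,2S)-1-[4-(benzyloxy)-3-methoxyphenyl]-2-[3-(benzyloxy)-2-bromo-6-chlorophenyl]-3-[(triisopropylsilyl)oxy]propan-1-ol
Product: 16 (2R,3S)-7-(benzyloxy)-2-[4-(benzyloxy)-3-methoxyphenyl]-4-chloro-3-{[(triisopropylsilyl)oxy]methyl}-2,3-dihydrobenzofuran
Conditions: CuI (10 mol %), 1,10-phenanthroline (20 mol %), Cs2CO3 (2 equiv), toluene, 110 °C, argon
Reagents that add atoms: none
Why: Cs2CO3 deprotonates the benzylic alcohol and the alkoxide binds phenanthroline-ligated monovalent copper, which inserts into the C7a–Br bond (oxidative addition to a trivalent aryl copper species) and then forms the O1–C7a bond by reductive elimination. The closest known reaction type is the intramolecular Ullmann-type etherification of aryl bromides by secondary alcohols that gives 2,3-dihydrobenzofurans. The five-membered ring closes in a 5-exo mode at the sp2 ipso carbon. No stereocentre is created, since no bond at C2 or C3 is made or broken, so the syn diol derivative 15 should map with retention onto the trans-2,3-disubstituted ring. Site selectivity between the two ortho halogens rests on the inertness of the C4 chloride toward copper at this temperature, chemoselectivity between the two oxygens rests on the silyl ether that masks the primary one, and exclusion of air suppresses copper-mediated oxidation of the benzylic alcohol.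

Step 10
Reactants: 16 (2R,3S)-7-(benzyloxy)-2-[4-(benzyloxy)-3-methoxyphenyl]-4-chloro-3-{[(triisopropylsilyl)oxy]methyl}-2,3-dihydrobenzofuran
Product: 17 (2R,3S)-7-(benzyloxy)-2-[4-(benzyloxy)-3-methoxyphenyl]-4-ethenyl-3-{[(triisopropylsilyl)oxy]methyl}-2,3-dihydrobenzofuran
Conditions: vinylboronic acid pinacol ester, Pd(OAc)2 (5 mol %), SPhos (10 mol %), K3PO4, toluene/H2O, 100 °C
Reagents that add atoms: 4,4,5,5-tetramethyl-2-vinyl-1,3,2-dioxaborolane, C=CB1OC(C)(C)C(C)(C)O1
Why: Suzuki–Miyaura coupling, in which the bulky electron-rich biaryl phosphine SPhos lets zerovalent palladium insert into the hindered, electron-rich C4–Cl bond (the only halogen left) before transmetalation with the vinylboronate and reductive elimination.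

Step 11
Reactants: 17 (2R,3S)-7-(benzyloxy)-2-[4-(benzyloxy)-3-methoxyphenyl]-4-ethenyl-3-{[(triisopropylsilyl)oxy]methyl}-2,3-dihydrobenzofuran
Product: 18 (2R,3S)-7-(benzyloxy)-2-[4-(benzyloxy)-3-methoxyphenyl]-3-{[(triisopropylsilyl)oxy]methyl}-2,3-dihydrobenzofuran-4-carbaldehyde
Conditions: OsO4 (2 mol %), NaIO4, 2,6-lutidine, dioxane/H2O, rt
Reagents that add atoms: osmium tetroxide (catalytic oxygen carrier), O=[Os](=O)(=O)=O; sodium periodate (terminal oxidant), [Na+].[O-]I(=O)(=O)=O
Why: Lemieux–Johnson oxidative cleavage (dihydroxylation, then periodate glycol cleavage) should convert the styrene into the aldehyde and is preferred to ozone because the electron-rich arenes and benzylic ethers are not attacked.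

Step 12
Reactants: 19 2,4,6-trihydroxyacetophenone
Product: 20 1-[2,4-bis(benzyloxy)-6-hydroxyphenyl]ethan-1-one
Conditions: BnBr (2.1 equiv), K2CO3, DMF, rt
Reagents that add atoms: benzyl bromide, BrCc1ccccc1
Why: Williamson etherification is expected to stop at the dibenzyl ether because the remaining ortho hydroxyl is held in a hydrogen bond to the acetyl carbonyl and is the least nucleophilic.

Step 13
Reactants: 18 (2R,3S)-7-(benzyloxy)-2-[4-(benzyloxy)-3-methoxyphenyl]-3-{[(triisopropylsilyl)oxy]methyl}-2,3-dihydrobenzofuran-4-carbaldehyde; 20 1-[2,4-bis(benzyloxy)-6-hydroxyphenyl]ethan-1-one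
Product: 21 (E)-1-[2,4-bis(benzyloxy)-6-hydroxyphenyl]-3-[(2R,3S)-7-(benzyloxy)-2-(4-(benzyloxy)-3-methoxyphenyl)-3-{[(triisopropylsilyl)oxy]methyl}-2,3-dihydrobenzofuran-4-yl]prop-2-en-1-one
Conditions: KOH (50% aq), EtOH/THF, rt
Reagents that add atoms: none
Why: Claisen–Schmidt condensation (crossed aldol, then E1cB dehydration) of the non-enolisable aldehyde with the methyl ketone should give the E-enone, the two stereocentres carrying no acidifying group and the silyl and benzyl ethers tolerating ethanolic KOH at room temperature.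

Step 14
Reactants: 21 (E)-1-[2,4-bis(benzyloxy)-6-hydroxyphenyl]-3-[(2R,3S)-7-(benzyloxy)-2-(4-(benzyloxy)-3-methoxyphenyl)-3-{[(triisopropylsilyl)oxy]methyl}-2,3-dihydrobenzofuran-4-yl]prop-2-en-1-one
Product: 22 5,7-bis(benzyloxy)-2-[(2R,3S)-7-(benzyloxy)-2-(4-(benzyloxy)-3-methoxyphenyl)-3-{[(triisopropylsilyl)oxy]methyl}-2,3-dihydrobenzofuran-4-yl]-4H-chromen-4-one
Conditions: I2 (10 mol %), DMSO, 120 °C
Reagents that add atoms: none
Why: Iodine-catalysed oxidative cyclisation of a 2'-hydroxychalcone, in which 6-endo oxa-Michael closure of the phenol onto the enone is followed by α-iodination and loss of HI (reoxidised to iodine by DMSO), should form the pyranone ring without any bond change at the dihydrofuran centres.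

Step 15
Reactants: 22 5,7-bis(benzyloxy)-2-[(2R,3S)-7-(benzyloxy)-2-(4-(benzyloxy)-3-methoxyphenyl)-3-{[(triisopropylsilyl)oxy]methyl}-2,3-dihydrobenzofuran-4-yl]-4H-chromen-4-one
Product: 24 5,7-bis(benzyloxy)-2-[(2R,3S)-7-(benzyloxy)-2-(4-(benzyloxy)-3-methoxyphenyl)-3-{[(triisopropylsilyl)oxy]methyl}-2,3-dihydrobenzofuran-4-yl]-3-hydroxy-4H-chromen-4-one, via flavone epoxide 23 (not isolated)
Conditions: DMDO (acetone solution), CH2Cl2, 0 °C → rt; then TsOH·H2O (cat.), CH2Cl2, rt
Reagents that add atoms: dimethyldioxirane, CC1(C)OO1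
Why: Epoxidation of the chromone C2=C3 double bond by the neutral oxidant DMDO, followed by acid-induced opening of the epoxide at C2 and loss of the C3 proton (epoxide-to-enol isomerisation), is the established 3-hydroxylation of 5,7-dialkoxyflavones and avoids the aurone formation expected from alkaline peroxide treatment of the chalcone.

Step 16
Reactants: 24 5,7-bis(benzyloxy)-2-[(2R,3S)-7-(benzyloxy)-2-(4-(benzyloxy)-3-methoxyphenyl)-3-{[(triisopropylsilyl)oxy]methyl}-2,3-dihydrobenzofuran-4-yl]-3-hydroxy-4H-chromen-4-one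
Product: 25 5,7-bis(benzyloxy)-2-[(2R,3S)-7-(benzyloxy)-2-(4-(benzyloxy)-3-methoxyphenyl)-3-(hydroxymethyl)-2,3-dihydrobenzofuran-4-yl]-3-hydroxy-4H-chromen-4-one
Conditions: HF·pyridine, pyridine, THF, 0 °C → rt
Reagents that add atoms: none
Why: Fluoride-driven Si–O cleavage (desilylation) by buffered HF·pyridine should free the primary alcohol and leave the benzyl ethers, the chromone and the benzylic C2–O1 bond untouched.

Step 17
Reactants: 25 5,7-bis(benzyloxy)-2-[(2R,3S)-7-(benzyloxy)-2-(4-(benzyloxy)-3-methoxyphenyl)-3-(hydroxymethyl)-2,3-dihydrobenzofuran-4-yl]-3-hydroxy-4H-chromen-4-one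
Product: 26 3,5,7-trihydroxy-2-[(2R,3S)-7-hydroxy-2-(4-hydroxy-3-methoxyphenyl)-3-(hydroxymethyl)-2,3-dihydrobenzofuran-4-yl]-4H-chromen-4-one
Conditions: H2 (1 atm), 10% Pd/C, THF/MeOH, rt
Reagents that add atoms: none
Why: Catalytic hydrogenolysis of the four benzyl aryl ethers is fast at one atmosphere and room temperature, conditions under which the tetrasubstituted chromone double bond and the cyclic benzylic C2–O1 ether are expected to persist if the reaction is stopped once the last benzyl group has gone.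

**Compound list**
1 | 2-bromo-3-hydroxybenzaldehyde | O=Cc1cccc(O)c1Br | starting material
2 | 2-bromo-6-chloro-3-hydroxybenzaldehyde | O=Cc1c(Cl)ccc(O)c1Br | intermediate
3 | 3-(benzyloxy)-2-bromo-6-chlorobenzaldehyde | O=Cc1c(Cl)ccc(OCc2ccccc2)c1Br | intermediate
4 | 1-(benzyloxy)-2-bromo-4-chloro-3-(2-methoxyethenyl)benzene (E/Z mixture) | COC=Cc1c(Cl)ccc(OCc2ccccc2)c1Br | intermediate
5 | 2-[3-(benzyloxy)-2-bromo-6-chlorophenyl]acetaldehyde | O=CCc1c(Cl)ccc(OCc2ccccc2)c1Br | intermediate (not isolated)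
6 | 2-[3-(benzyloxy)-2-bromo-6-chlorophenyl]acetic acid | OC(=O)Cc1c(Cl)ccc(OCc2ccccc2)c1Br | intermediate
7 | (R)-4-benzyl-2-oxazolidinone | O=C1N[C@H](Cc2ccccc2)CO1 | starting material
8 | 2-[3-(benzyloxy)-2-bromo-6-chlorophenyl]acetic pivalic anhydride | CC(C)(C)C(=O)OC(=O)Cc1c(Cl)ccc(OCc2ccccc2)c1Br | intermediate (not isolated)
9 | (R)-4-benzyl-3-{2-[3-(benzyloxy)-2-bromo-6-chlorophenyl]acetyl}oxazolidin-2-one | O=C(Cc1c(Cl)ccc(OCc2ccccc2)c1Br)N1C(=O)OC[C@H]1Cc1ccccc1 | intermediate
10 | 4-(benzyloxy)-3-methoxybenzaldehyde (O-benzylvanillin) | COc1cc(C=O)ccc1OCc1ccccc1 | starting material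
11 | dibutylboron (Z)-enolate of 9 | CCCCB(CCCC)O/C(=C\c1c(Cl)ccc(OCc2ccccc2)c1Br)N1C(=O)OC[C@H]1Cc1ccccc1 | intermediate (not isolated)
12 | O-dibutylboryl aldolate of 13 | COc1cc([C@H](OB(CCCC)CCCC)[C@H](C(=O)N2C(=O)OC[C@H]2Cc2ccccc2)c2c(Cl)ccc(OCc3ccccc3)c2Br)ccc1OCc1ccccc1 | intermediate (not isolated)
13 | (R)-4-benzyl-3-[(2R,3R)-3-[4-(benzyloxy)-3-methoxyphenyl]-2-[3-(benzyloxy)-2-bromo-6-chlorophenyl]-3-hydroxypropanoyl]oxazolidin-2-one | COc1cc([C@H](O)[C@H](C(=O)N2C(=O)OC[C@H]2Cc2ccccc2)c2c(Cl)ccc(OCc3ccccc3)c2Br)ccc1OCc1ccccc1 | intermediate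
14 | (1R,2S)-1-[4-(benzyloxy)-3-methoxyphenyl]-2-[3-(benzyloxy)-2-bromo-6-chlorophenyl]propane-1,3-diol | COc1cc([C@H](O)[C@H](CO)c2c(Cl)ccc(OCc3ccccc3)c2Br)ccc1OCc1ccccc1 | intermediate
15 | (1R,2S)-1-[4-(benzyloxy)-3-methoxyphenyl]-2-[3-(benzyloxy)-2-bromo-6-chlorophenyl]-3-[(triisopropylsilyl)oxy]propan-1-ol | COc1cc([C@H](O)[C@H](CO[Si](C(C)C)(C(C)C)C(C)C)c2c(Cl)ccc(OCc3ccccc3)c2Br)ccc1OCc1ccccc1 | intermediate
16 | (2R,3S)-7-(benzyloxy)-2-[4-(benzyloxy)-3-methoxyphenyl]-4-chloro-3-{[(triisopropylsilyl)oxy]methyl}-2,3-dihydrobenzofuran | COc1cc([C@@H]2Oc3c(OCc4ccccc4)ccc(Cl)c3[C@H]2CO[Si](C(C)C)(C(C)C)C(C)C)ccc1OCc1ccccc1 | intermediate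
17 | (2R,3S)-7-(benzyloxy)-2-[4-(benzyloxy)-3-methoxyphenyl]-4-ethenyl-3-{[(triisopropylsilyl)oxy]methyl}-2,3-dihydrobenzofuran | COc1cc([C@@H]2Oc3c(OCc4ccccc4)ccc(C=C)c3[C@H]2CO[Si](C(C)C)(C(C)C)C(C)C)ccc1OCc1ccccc1 | intermediate
18 | (2R,3S)-7-(benzyloxy)-2-[4-(benzyloxy)-3-methoxyphenyl]-3-{[(triisopropylsilyl)oxy]methyl}-2,3-dihydrobenzofuran-4-carbaldehyde | COc1cc([C@@H]2Oc3c(OCc4ccccc4)ccc(C=O)c3[C@H]2CO[Si](C(C)C)(C(C)C)C(C)C)ccc1OCc1ccccc1 | intermediate
19 | 2,4,6-trihydroxyacetophenone | CC(=O)c1c(O)cc(O)cc1O | starting material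
20 | 1-[2,4-bis(benzyloxy)-6-hydroxyphenyl]ethan-1-one | CC(=O)c1c(O)cc(OCc2ccccc2)cc1OCc1ccccc1 | intermediate
21 | (E)-1-[2,4-bis(benzyloxy)-6-hydroxyphenyl]-3-[(2R,3S)-7-(benzyloxy)-2-(4-(benzyloxy)-3-methoxyphenyl)-3-{[(triisopropylsilyl)oxy]methyl}-2,3-dihydrobenzofuran-4-yl]prop-2-en-1-one | COc1cc([C@@H]2Oc3c(OCc4ccccc4)ccc(/C=C/C(=O)c4c(O)cc(OCc5ccccc5)cc4OCc4ccccc4)c3[C@H]2CO[Si](C(C)C)(C(C)C)C(C)C)ccc1OCc1ccccc1 | intermediate
22 | 5,7-bis(benzyloxy)-2-[(2R,3S)-7-(benzyloxy)-2-(4-(benzyloxy)-3-methoxyphenyl)-3-{[(triisopropylsilyl)oxy]methyl}-2,3-dihydrobenzofuran-4-yl]-4H-chromen-4-one | COc1cc([C@@H]2Oc3c(OCc4ccccc4)ccc(-c4cc(=O)c5c(OCc6ccccc6)cc(OCc6ccccc6)cc5o4)c3[C@H]2CO[Si](C(C)C)(C(C)C)C(C)C)ccc1OCc1ccccc1 | intermediate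
23 | 2,3-epoxide of flavone 22 (mixture at the oxirane carbons) | COc1cc([C@@H]2Oc3c(OCc4ccccc4)ccc(C45OC4C(=O)c4c(OCc6ccccc6)cc(OCc6ccccc6)cc4O5)c3[C@H]2CO[Si](C(C)C)(C(C)C)C(C)C)ccc1OCc1ccccc1 | intermediate (not isolated)
24 | 5,7-bis(benzyloxy)-2-[(2R,3S)-7-(benzyloxy)-2-(4-(benzyloxy)-3-methoxyphenyl)-3-{[(triisopropylsilyl)oxy]methyl}-2,3-dihydrobenzofuran-4-yl]-3-hydroxy-4H-chromen-4-one | COc1cc([C@@H]2Oc3c(OCc4ccccc4)ccc(-c4oc5cc(OCc6ccccc6)cc(OCc6ccccc6)c5c(=O)c4O)c3[C@H]2CO[Si](C(C)C)(C(C)C)C(C)C)ccc1OCc1ccccc1 | intermediate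
25 | 5,7-bis(benzyloxy)-2-[(2R,3S)-7-(benzyloxy)-2-(4-(benzyloxy)-3-methoxyphenyl)-3-(hydroxymethyl)-2,3-dihydrobenzofuran-4-yl]-3-hydroxy-4H-chromen-4-one | COc1cc([C@@H]2Oc3c(OCc4ccccc4)ccc(-c4oc5cc(OCc6ccccc6)cc(OCc6ccccc6)c5c(=O)c4O)c3[C@H]2CO)ccc1OCc1ccccc1 | intermediate
26 | 3,5,7-trihydroxy-2-[(2R,3S)-7-hydroxy-2-(4-hydroxy-3-methoxyphenyl)-3-(hydroxymethyl)-2,3-dihydrobenzofuran-4-yl]-4H-chromen-4-one | COc1cc([C@@H]2Oc3c(O)ccc(-c4oc5cc(O)cc(O)c5c(=O)c4O)c3[C@H]2CO)ccc1O | target

**Step count**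
Total: 17 steps. Longest linear sequence: 16 steps (steps 1–11 and 13–17); step 12 is a one-step side branch.

**Steps most likely to fail**

Step 6 (Evans aldol). Carbon–carbon bond formation may be slow or poorly selective because the enolate carbon carries an aryl ring with two ortho halogens. The adduct may also epimerise or undergo retro-aldol cleavage through its doubly activated α-hydrogen during work-up. The fallback replaces the reversible aldol by an irreversible acylation followed by a chelation-controlled reduction.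
- It sets out from acid 6. Through mixed anhydride 8, coupling with (S)-4-benzyl-2-oxazolidinone would give (S)-4-benzyl-3-{2-[3-(benzyloxy)-2-bromo-6-chlorophenyl]acetyl}oxazolidin-2-one F1.
- Its chelated sodium Z-enolate (NaHMDS, THF, −78 °C) would be C-acylated by 4-(benzyloxy)-3-methoxybenzoyl chloride on the face away from the auxiliary benzyl group. This would give (S)-4-benzyl-3-[(2R)-3-[4-(benzyloxy)-3-methoxyphenyl]-2-[3-(benzyloxy)-2-bromo-6-chlorophenyl]-3-oxopropanoyl]oxazolidin-2-one F2.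
- Zn(BH4)2 (CH2Cl2/Et2O, −20 °C) would reduce the ketone inside a zinc chelate from the side opposite the α-aryl group. The syn product would be (S)-4-benzyl-3-[(2R,3R)-3-[4-(benzyloxy)-3-methoxyphenyl]-2-[3-(benzyloxy)-2-bromo-6-chlorophenyl]-3-hydroxypropanoyl]oxazolidin-2-one F3.
- LiBH4 would then cleave the auxiliary and the route is rejoined at diol 14.
- The (S)-auxiliary is needed because the chelated enolate is acylated on the face opposite to the one the boron aldol uses.

Step 9 (copper-catalysed ring closure). Oxidative addition may be slow at a bromide flanked by the benzyloxy group and the branched side chain. Protodebromination, copper-mediated oxidation of the benzylic alcohol, or transfer of the silyl group to the alkoxide could then overtake ring closure. The fallback reverses the polarity of the closure and forms O1–C2 in place of O1–C7a.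
- It sets out from 15. Deprotonation and bromine–lithium exchange (n-BuLi, 2.2 equiv, THF, −78 °C), trapping with B(OMe)3 and aqueous work-up would give {6-(benzyloxy)-3-chloro-2-[(1R,2S)-1-(4-(benzyloxy)-3-methoxyphenyl)-1-hydroxy-3-((triisopropylsilyl)oxy)propan-2-yl]phenyl}boronic acid F4.
- Oxidation with H2O2/NaOH would give (1R,2S)-2-[3-(benzyloxy)-6-chloro-2-hydroxyphenyl]-1-[4-(benzyloxy)-3-methoxyphenyl]-3-[(triisopropylsilyl)oxy]propan-1-ol F5.
- Catalytic TsOH in CH2Cl2 would ionise the para-benzyloxy-stabilised benzylic alcohol and the phenol would trap the cation in a 5-exo closure. The untouched C3 centre would direct the aryl group trans to the silyloxymethyl group, so the route is rejoined at 16.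

Step 15 (flavone 3-hydroxylation). DMDO may attack the electron-rich guaiacyl ring or the benzylic C2–H of the dihydrofuran faster than the electron-poor, shielded chromone double bond. The epoxide may also rearrange with ring contraction on acid treatment. The fallback installs the oxygen by directed metalation in place of epoxidation.
- It sets out from flavone 22. LDA (THF, −78 °C) would lithiate the chromone C3 next to the carbonyl group, and B(OMe)3 followed by aqueous work-up would give {5,7-bis(benzyloxy)-2-[(2R,3S)-7-(benzyloxy)-2-(4-(benzyloxy)-3-methoxyphenyl)-3-(((triisopropylsilyl)oxy)methyl)-2,3-dihydrobenzofuran-4-yl]-4-oxo-4H-chromen-3-yl}boronic acid F6.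
- H2O2/AcOH would oxidise the C–B bond to C–OH and the route is rejoined at 24.

**Further compounds**
F1 | step 6 | (S)-4-benzyl-3-{2-[3-(benzyloxy)-2-bromo-6-chlorophenyl]acetyl}oxazolidin-2-one | O=C(Cc1c(Cl)ccc(OCc2ccccc2)c1Br)N1C(=O)OC[C@@H]1Cc1ccccc1
F2 | step 6 | (S)-4-benzyl-3-[(2R)-3-[4-(benzyloxy)-3-methoxyphenyl]-2-[3-(benzyloxy)-2-bromo-6-chlorophenyl]-3-oxopropanoyl]oxazolidin-2-one | COc1cc(C(=O)[C@H](C(=O)N2C(=O)OC[C@@H]2Cc2ccccc2)c2c(Cl)ccc(OCc3ccccc3)c2Br)ccc1OCc1ccccc1
F3 | step 6 | (S)-4-benzyl-3-[(2R,3R)-3-[4-(benzyloxy)-3-methoxyphenyl]-2-[3-(benzyloxy)-2-bromo-6-chlorophenyl]-3-hydroxypropanoyl]oxazolidin-2-one | COc1cc([C@H](O)[C@H](C(=O)N2C(=O)OC[C@@H]2Cc2ccccc2)c2c(Cl)ccc(OCc3ccccc3)c2Br)ccc1OCc1ccccc1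
F4 | step 9 | {6-(benzyloxy)-3-chloro-2-[(1R,2S)-1-(4-(benzyloxy)-3-methoxyphenyl)-1-hydroxy-3-((triisopropylsilyl)oxy)propan-2-yl]phenyl}boronic acid | COc1cc([C@H](O)[C@H](CO[Si](C(C)C)(C(C)C)C(C)C)c2c(Cl)ccc(OCc3ccccc3)c2B(O)O)ccc1OCc1ccccc1
F5 | step 9 | (1R,2S)-2-[3-(benzyloxy)-6-chloro-2-hydroxyphenyl]-1-[4-(benzyloxy)-3-methoxyphenyl]-3-[(triisopropylsilyl)oxy]propan-1-ol | COc1cc([C@H](O)[C@H](CO[Si](C(C)C)(C(C)C)C(C)C)c2c(Cl)ccc(OCc3ccccc3)c2O)ccc1OCc1ccccc1
F6 | step 15 | {5,7-bis(benzyloxy)-2-[(2R,3S)-7-(benzyloxy)-2-(4-(benzyloxy)-3-methoxyphenyl)-3-(((triisopropylsilyl)oxy)methyl)-2,3-dihydrobenzofuran-4-yl]-4-oxo-4H-chromen-3-yl}boronic acid | COc1cc([C@@H]2Oc3c(OCc4ccccc4)ccc(-c4oc5cc(OCc6ccccc6)cc(OCc6ccccc6)c5c(=O)c4B(O)O)c3[C@H]2CO[Si](C(C)C)(C(C)C)C(C)C)ccc1OCc1ccccc1
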